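## Retrosynthetic overview
1. The target comes from a bis-silyl-protected triethylsilyl enol ether by fluoride desilylation. The released enolate is protonated reversibly, and this sets C1 trans to C6.
2. Key disconnection, C6–phenyl: the enone β-carbon is turned into the nucleophilic end of a 1-silyloxyallyl-nickel species (a homoenolate) and joined to iodobenzene. Both carbons are natively electrophilic. A chiral ligand sets C6 on an achiral precursor.
3. The achiral 1-aroylcyclohexa-1,4-diene comes from a para-selective Diels–Alder reaction of myrcene with an aryl ethynyl ketone. This is the only ring that is built; both benzene rings are bought.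
4. The ynone comes from ethynylmagnesium bromide and bis-silylated 2,4-dihydroxy-6-methoxybenzaldehyde, followed by oxidation.

Assumption: 2,4-dihydroxy-6-methoxybenzaldehyde is treated as a catalogue compound (otherwise it is one Vilsmeier formylation from 5-methoxyresorcinol).

## Route

Step 1
Reactants: 1 2,4-dihydroxy-6-methoxybenzaldehyde
Product: 2 2,4-bis[(tert-butyldimethylsilyl)oxy]-6-methoxybenzaldehyde
Conditions: TBSCl (2.6 equiv), imidazole (5 equiv), DMF, rt to 40 °C
Reagents that add atoms: tert-butyldimethylsilyl chloride, CC(C)(C)[Si](C)(C)Cl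
Why: Imidazole-promoted O-silylation masks both phenols, because a free ortho-phenol would quench the Grignard reagent and later close onto the ynone to give a chromone; no stereocentre is involved.

Step 2
Reactants: 2 2,4-bis[(tert-butyldimethylsilyl)oxy]-6-methoxybenzaldehyde; 3 ethynylmagnesium bromide
Product: 4 (±)-1-{2,4-bis[(tert-butyldimethylsilyl)oxy]-6-methoxyphenyl}prop-2-yn-1-ol
Conditions: 3 (1.5 equiv), THF, −78 to 0 °C; then H2O
Reagents that add atoms: none
Why: Grignard alkynylation works because the small sp nucleophile reaches the hindered, non-enolisable aldehyde, and keeping the magnesium alkoxide cold suppresses O-to-O silyl migration; the carbinol centre is racemic and is erased in step 3.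

Step 3
Reactants: 4 (±)-1-{2,4-bis[(tert-butyldimethylsilyl)oxy]-6-methoxyphenyl}prop-2-yn-1-ol
Product: 5 1-{2,4-bis[(tert-butyldimethylsilyl)oxy]-6-methoxyphenyl}prop-2-yn-1-one
Conditions: MnO2 (15 equiv), CH2Cl2, rt
Reagents that add atoms: none
Why: MnO2 oxidises the doubly activated (benzylic and propargylic) alcohol to the terminal ynone without touching the silyl ethers; no stereocentre is involved.

Step 4
Reactants: 5 1-{2,4-bis[(tert-butyldimethylsilyl)oxy]-6-methoxyphenyl}prop-2-yn-1-one; 6 myrcene (7-methyl-3-methyleneocta-1,6-diene)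
Product: 7 {2,4-bis[(tert-butyldimethylsilyl)oxy]-6-methoxyphenyl}[4-(4-methylpent-3-en-1-yl)cyclohexa-1,4-dien-1-yl]methanone
Conditions: 6 (3 equiv), Me2AlCl (30 mol %), CH2Cl2, −40 to 0 °C, argon
Reagents that add atoms: none
Why: This Lewis-acid-catalysed normal-electron-demand Diels–Alder reaction follows the para rule (the diene CH2 next to the substituted carbon bonds to the alkyne CH), so the homoprenyl group ends up 1,4 to the acyl-bearing carbon, and the skipped-diene product is achiral so no stereocontrol is needed.

Step 5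
Reactants: 7 {2,4-bis[(tert-butyldimethylsilyl)oxy]-6-methoxyphenyl}[4-(4-methylpent-3-en-1-yl)cyclohexa-1,4-dien-1-yl]methanone; 8 iodobenzene
Product: 10 (2,4-dihydroxy-6-methoxyphenyl)[(1R,6R)-4-(4-methylpent-3-en-1-yl)-6-phenylcyclohex-3-en-1-yl]methanone (target), via triethylsilyl enol ether 9 (not isolated)
Conditions: 8 (1.5 equiv), NiCl2(dme) (10 mol %), i-Pr-BiOX (12 mol %, antipode chosen for (1R,6R)-10), Mn powder (2 equiv), Et3SiCl (1.5 equiv), DMF, 25 °C; filter, then Bu4NF·3H2O (5 equiv), THF, 0 °C to rt
Reagents that add atoms: none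
Why: Proposed new method: zerovalent nickel and Et3SiCl convert the s-cis enone of 7 into an η3-1-(triethylsilyloxy)allylnickel chloride, a homoenolate in which the formerly electrophilic C6 is the nucleophilic terminus; Mn reduces it to monovalent nickel, PhI adds oxidatively, and the trivalent (allyl)(phenyl)nickel eliminates reductively at the less hindered C6, while the twofold-symmetric bis(oxazoline) shields one allyl face and so fixes C6 (the ligand antipode is to be confirmed by the optical rotation of 10); fluoride then frees the enolate and both phenols, and reversible protonation in the basic medium settles on the diequatorial trans (1R,6R) ketone; the closest known reaction types are the racemic nickel-catalysed reductive conjugate addition of aryl halides to enones with a chlorosilane and Mn, and BiOX–nickel enantioselective cross-electrophile couplings.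

## Compound list
1 | 2,4-dihydroxy-6-methoxybenzaldehyde | COc1cc(O)cc(O)c1C=O | starting material
2 | 2,4-bis[(tert-butyldimethylsilyl)oxy]-6-methoxybenzaldehyde | COc1cc(O[Si](C)(C)C(C)(C)C)cc(O[Si](C)(C)C(C)(C)C)c1C=O | intermediate
3 | ethynylmagnesium bromide | C#C[Mg]Br | starting material
4 | (±)-1-{2,4-bis[(tert-butyldimethylsilyl)oxy]-6-methoxyphenyl}prop-2-yn-1-ol (racemic) | COc1cc(O[Si](C)(C)C(C)(C)C)cc(O[Si](C)(C)C(C)(C)C)c1C(O)C#C | intermediate
5 | 1-{2,4-bis[(tert-butyldimethylsilyl)oxy]-6-methoxyphenyl}prop-2-yn-1-one | COc1cc(O[Si](C)(C)C(C)(C)C)cc(O[Si](C)(C)C(C)(C)C)c1C(=O)C#C | intermediate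
6 | myrcene | C=CC(=C)CCC=C(C)C | starting material
7 | {2,4-bis[(tert-butyldimethylsilyl)oxy]-6-methoxyphenyl}[4-(4-methylpent-3-en-1-yl)cyclohexa-1,4-dien-1-yl]methanone (achiral) | COc1cc(O[Si](C)(C)C(C)(C)C)cc(O[Si](C)(C)C(C)(C)C)c1C(=O)C1=CCC(CCC=C(C)C)=CC1 | intermediate
8 | iodobenzene | Ic1ccccc1 | starting material
9 | triethyl({2,4-bis[(tert-butyldimethylsilyl)oxy]-6-methoxyphenyl}[(6S)-4-(4-methylpent-3-en-1-yl)-6-phenylcyclohex-3-en-1-ylidene]methoxy)silane; enol ether geometry not defined; C6 has the same spatial arrangement as 6R in 10 (the label changes through a priority switch) | COc1cc(O[Si](C)(C)C(C)(C)C)cc(O[Si](C)(C)C(C)(C)C)c1C(O[Si](CC)(CC)CC)=C1CC=C(CCC=C(C)C)C[C@H]1c1ccccc1 | intermediate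
10 | (2,4-dihydroxy-6-methoxyphenyl)[(1R,6R)-4-(4-methylpent-3-en-1-yl)-6-phenylcyclohex-3-en-1-yl]methanone | COc1cc(O)cc(O)c1C(=O)[C@@H]1CC=C(CCC=C(C)C)C[C@H]1c1ccccc1 | target

## Step count and risks
Total step count: 5. Longest linear sequence: 5 (1 → 2 → 4 → 5 → 7 → 10).

**Step 5 (highest risk).**
- Risks: the allylnickel has to form next to a di-ortho-substituted aryl group. The skipped diene may chelate nickel or be isomerised or aromatised. The level and sense of enantioselectivity are untested.
- Fallback: set out from 7 and use a boron homoenolate instead of the nickel one.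
- CuCl/NaOt-Bu/Josiphos-catalysed conjugate borylation with B2pin2 and MeOH in THF, using the ligand enantiomer that delivers the 6S centre, gives the β-boryl ketone F1, with boron on the ring face opposite to the future phenyl group.
- KHF2 in aqueous MeOH converts the boronate and also strips both phenolic silyl ethers, giving the potassium trifluoroborate F2.
- A Suzuki–Miyaura coupling with bromobenzene (Pd(OAc)2, XPhos, K2CO3, CPME/H2O, 90 °C) follows. It is expected to run with inversion, as it does for secondary β-carbonyl trifluoroborates. This installs the phenyl group while the hot carbonate equilibrates C1 to trans.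
- The route is rejoined at 10.

**Step 4.**
- Risks: the meta regioisomer, Lewis-acid-induced oligomerisation of myrcene, chloride addition to the ynone, and air aromatisation of 7.
- Fallback: set out from 4 and 6 and carry out the cycloaddition before the oxidation.
- A CoBr2(dppe)/Zn/ZnI2-catalysed neutral [4+2] reaction (CH2Cl2, rt) of the unactivated alkyne of 4 with myrcene is para-selective through ligand control rather than through LUMO lowering. It gives the dienyl carbinol F3.
- Dess–Martin periodinane (CH2Cl2, NaHCO3, 0 °C) oxidises F3, and the route is rejoined at 7.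

**Step 3.**
- Risks: slow oxidation of the crowded carbinol and loss of the sensitive terminal ynone on the large MnO2 surface.
- Fallback: set out from 2 and reach the ynone by acyl substitution, with no propargylic oxidation.
- Pinnick oxidation (NaClO2, NaH2PO4, 2-methyl-2-butene, t-BuOH/H2O) gives the benzoic acid F4.
- (COCl)2 with catalytic DMF, then MeNHOMe·HCl and Et3N, gives the Weinreb amide F5.
- Ethynylmagnesium bromide 3 (THF, 0 °C) then delivers the ynone, and the route is rejoined at 5.

## Further compounds
F1 | step 5 | {2,4-bis[(tert-butyldimethylsilyl)oxy]-6-methoxyphenyl}[(6S)-4-(4-methylpent-3-en-1-yl)-6-(4,4,5,5-tetramethyl-1,3,2-dioxaborolan-2-yl)cyclohex-3-en-1-yl]methanone (C1 epimers) | COc1cc(O[Si](C)(C)C(C)(C)C)cc(O[Si](C)(C)C(C)(C)C)c1C(=O)C1CC=C(CCC=C(C)C)C[C@@H]1B1OC(C)(C)C(C)(C)O1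
F2 | step 5 | potassium {(6S)-1-(2,4-dihydroxy-6-methoxybenzoyl)-4-(4-methylpent-3-en-1-yl)cyclohex-3-en-6-yl}trifluoroborate (ring numbered as in 10; C1 epimers) | COc1cc(O)cc(O)c1C(=O)C1CC=C(CCC=C(C)C)C[C@@H]1[B-](F)(F)F.[K+]
F3 | step 4 | {2,4-bis[(tert-butyldimethylsilyl)oxy]-6-methoxyphenyl}[4-(4-methylpent-3-en-1-yl)cyclohexa-1,4-dien-1-yl]methanol (racemic) | COc1cc(O[Si](C)(C)C(C)(C)C)cc(O[Si](C)(C)C(C)(C)C)c1C(O)C1=CCC(CCC=C(C)C)=CC1
F4 | step 3 | 2,4-bis[(tert-butyldimethylsilyl)oxy]-6-methoxybenzoic acid | COc1cc(O[Si](C)(C)C(C)(C)C)cc(O[Si](C)(C)C(C)(C)C)c1C(=O)O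
F5 | step 3 | 2,4-bis[(tert-butyldimethylsilyl)oxy]-N,6-dimethoxy-N-methylbenzamide | COc1cc(O[Si](C)(C)C(C)(C)C)cc(O[Si](C)(C)C(C)(C)C)c1C(=O)N(C)OC
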